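## Structural features

The target 13 is one carbocycle, a 2,6,6-trimethylcyclohex-2-ene, numbered here C1 (CH bearing the C7H2–O arm), C2(Me)=C3H, C4H2, C5 (CH–O-acyl) and C6 (CMe2). The arm is joined through an aryl ether oxygen to C7 of a coumarin, and the C5 oxygen carries a 3-methylbutanoate (isovalerate). There are two stereocentres, C1 (S) and C5 (R). They flank the quaternary C6, and the C7 arm and the C5 oxygen are cis. The fragile groups are the coumarin lactone with its conjugated C3=C4 bond, the C5 ester (a leaving group whenever a carbonyl sits at C3), and the non-conjugated C2=C3 olefin next to the allylic C1–H; the cis C5 and C7 oxygens also allow acyl transfer. The real difficulty is the C5–C6–C1 triad: a fully substituted carbon between two stereocentres that must be set in absolute terms, with the olefin placed regiospecifically at C2=C3. The key step uses the fact that C5(O)–C6(Me)2 is the skeleton of isobutyraldehyde and that C7–C1–C2(Me)–C3–C4 is a 3-methylpent-3-en-2-one. Joining C6 to C1 (Michael) and C4 to C5 (aldol) builds the ring, the quaternary carbon and both stereocentres in one operation, and leaves a carbonyl at C3, the carbon where the olefin must end.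

## Logic of the disconnections

**13 ⇒ 11 + 12.** The C7–O(aryl) bond is cut. It is the only bond between the two halves, and 12 carries a lactone and a conjugated double bond that should not see triflation, palladium hydride or an enolisable ketone. The gain is that all earlier chemistry runs on a C15 monocycle. The forward step must substitute at a β-branched primary carbon under near-neutral conditions that spare the C5 ester.

**11 ⇒ 10.** The C7–OH is traced back to a 4-methoxybenzyl ether. The C7 oxygen has to be present from the first step, so it needs a mask that survives amine/acid catalysis, acylation, triflation and palladium/formate, and that comes off without base, acid or hydrogen. The forward step must oxidise the electron-rich arene selectively over the olefin and must not trigger acyl transfer from O5 to O7.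

**10 ⇒ 9.** The vinylic C3–H bond is traced to a C3–OTf bond. Exchanging an sp2 C–O bond for C–H fixes the olefin position, so the regiochemical question is moved back to an enolisation. The forward reduction must tolerate the ester; the C5 ester is homoallylic, so no π-allyl pathway is open.

**9 ⇒ 8.** The C2=C3 enol derivative is traced to the C3 ketone with a C2–H. This ketone is what the annulation leaves, and the C2 stereocentre is dispensable. The forward step must enolise toward the tertiary C2 and not toward C4, by a process that forms no enolate, because C5 carries a leaving group β to the carbonyl.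

**8 ⇒ 6 + 7.** The acyl C–O bond at C5 is cut. Placing the final ester directly after ring construction makes it serve as the protecting group, saving a silylation and a desilylation, and it blocks the retro-aldol that would threaten C5. The forward step must acylate a hindered secondary alcohol next to a quaternary carbon without E1cB elimination.

**6 ⇒ 5 ⇒ 3 + 4.** The C4–C5 bond (aldol) and then the C6–C1 bond (Michael) are cut. This is the only disconnection that removes the ring, the quaternary carbon and both stereocentres at once and ends in two achiral compounds. The forward step needs catalyst control of the enone face at C1, thermodynamic control at C5, a cross reaction between two hindered carbons, and a stop at the ketol stage.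

**3 ⇒ 1 + 2.** The enone C=C bond (C1=C2 of the later ring) is cut by carbonyl olefination. Both pieces are purchasable and no protecting-group step is needed. The forward step must give the (E)-olefin, so that a single iminium geometry is offered to the catalyst.

## Other disconnections considered

**Alternative 1:** The cut is the C5–O bond, seen as an oxygen insertion between C5 and C7 of a cyclobutanone.
- **Forward key step:** the bicyclic enone A1 (chrysanthenone series) is epoxidised on the face away from the gem-dimethyl bridge to A2. Peracid or alkaline H2O2 then converts A2 into the bridged γ-lactone A3 by a Baeyer–Villiger shift of C5 with retention.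
- **In favour:** all seven carbons C1–C7 and both stereocentres are already present in a rigid bicycle. The cis relation of the C7 arm and the C5 oxygen is enforced by the bridge and not by an equilibrium. Ring strain should make the oxidation fast. C1 sits next to the epoxide carbon and should be the poorer migrating group, which directs insertion to the C5 side.
- **Against:** A1 is not a standard catalogue compound in enantiopure form. It comes from a photochemical 1,3-shift in the pinane series, which can pass through a ketene and so puts enantiopurity at risk. The olefin must travel as an epoxide and be regenerated late by deoxygenation beside an ester and possibly the coumarin. The lactone must be reduced to the C5/C7 diol without disturbing the epoxide, and the two hydroxyls must then be told apart.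
- **Comparison:** on structure this plan is the better one for relative stereocontrol, and it avoids forming the congested C6–C1 bond. On mechanism its key step is a fully precedented reaction class and is therefore also the better one. On step economy it is about equal, roughly eight operations with a photochemical step and an epoxide on/off pair. The chosen plan is preferred because its absolute configuration comes from a catalyst available in both hands and because the olefin never needs masking.

**Alternative 2:** The cut is the C1–C2 bond, formed by ring contraction; the arm carbon C7 is the former ring carbonyl of a cycloheptenone.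
- **Forward key step:** photolysis of the α-diazo ketone A5 in methanol should give a ketene by Wolff shift of the vinylic C2, which methanol traps as the ester A6.
- **In favour:** the C2-methyl, gem-dimethyl and carbonyl pattern maps onto the cheap achiral dienone A4 (eucarvone). C7 arrives at an oxidation level that reduces directly to the alcohol. Vinyl groups migrate well in Wolff rearrangements. The C6–C1 bond pre-exists, so no hindered C–C bond has to be made.
- **Against:** A4 is achiral, so C5 must be introduced by an asymmetric oxygenation of the γ,δ-double bond of a dienone. Diazo transfer to the CH2 next to the quaternary carbon needs an activating acyl group and its removal. C1 is set only when the ketene-derived enol is protonated, under 1,3-induction across C6, and the cis outcome is not assured. The β,γ-unsaturated ester A6 can slip into conjugation or epimerise at C1. After A6 four more steps follow (reduction, etherification, desilylation, acylation).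
- **Comparison:** on mechanism the key step is a known reaction class and is the better one in that respect. On structure it is weaker, since neither stereocentre is set by a reliable element. On step economy it is worse, about ten to eleven steps against seven.

**Alternative 3:** The cut is the C3–C4 bond.
- **Forward key step:** with Co(dmgH)2(py)Cl and visible light the cis iodolactone A7 should give a primary radical at C4. This adds 6-endo to the CH2 terminus of the isopropenyl group, and divalent cobalt then removes a β-hydrogen from the tertiary radical to give the bridged unsaturated lactone A8.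
- **In favour:** the lactone tether holds the radical next to the alkene and guarantees the cis C1/C5 relation. Attack at the unsubstituted terminus of a 1,1-disubstituted alkene is the normal polarity- and sterics-matched mode. A8 already carries the C2=C3 olefin and both C–O bonds, so only reduction to the diol, etherification at the primary hydroxyl and acylation remain.
- **Against:** hydrogen loss from the tertiary radical can occur from C3 or from the methyl group, so an exocyclic isomer is a likely companion. A7 must be made as a single enantiomer and as the cis isomer, which requires an asymmetric halolactonisation or a resolution of a γ,δ-unsaturated acid that already holds the quaternary carbon. The centre α to the lactone carbonyl is epimerisable.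
- **Comparison:** on step economy after the key step this plan is the better one (three steps against five). On mechanism it is at least the equal of the chosen plan, since dehydrogenative radical cyclisations of alkyl iodides under cobaloxime catalysis are an established type. On structure it leaves the origin of absolute configuration unsolved and moves the regiochemical risk from an enolisation to a hydrogen abstraction. The overall length should be similar.

Key step: step 2

Assumption: the primary amine is taken as whichever pseudoenantiomer directs the enamine to the Re face of the β-carbon of 3, which gives (S)-C1.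

## Route

Step 1
Reactants: 1 2-[(4-methoxybenzyl)oxy]acetaldehyde; 2 3-(triphenylphosphoranylidene)butan-2-one
Product: 3 (E)-5-[(4-methoxybenzyl)oxy]-3-methylpent-3-en-2-one
Conditions: PhMe, 90 °C
Reagents that add atoms: none
Why: Wittig olefination of an aldehyde with a stabilized α-methyl acyl ylide; the reversible addition of stabilized ylides should place the acetyl group trans to the CH2O substituent, giving the (E)-trisubstituted enone, and no stereocentre is formed.

Step 2
Reactants: 3 (E)-5-[(4-methoxybenzyl)oxy]-3-methylpent-3-en-2-one; 4 isobutyraldehyde (2-methylpropanal)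
Product: 6 (2S,3S,5R)-5-hydroxy-3-{[(4-methoxybenzyl)oxy]methyl}-2,4,4-trimethylcyclohexan-1-one, via keto aldehyde Michael adduct 5 (not isolated)
Conditions: 9-amino-9-deoxy-epi-quinine or 9-amino-9-deoxy-epi-quinidine (20 mol %, the one that delivers the (3S) adduct 5), 2-fluorobenzoic acid (40 mol %), 4 (4 equiv), PhMe (1 M), 30–40 °C
Reagents that add atoms: none
Why: Proposed new method: the primary amine salt should form a secondary enamine with 4 and an iminium ion with 3, the fully substituted enamine carbon (C6) should add to the iminium β-carbon (C1), and after hydrolysis to 5 the acetyl methyl (C4, as enol or enamine) should add to the neopentyl aldehyde (C5). The closest known reaction type is the primary-amine-catalysed Michael/aldol (Robinson-type) annulation of α-branched aldehydes with vinyl ketones, taken together with the known iminium activation of α-branched acyclic enones by 9-amino-9-deoxy-epi-cinchona salts; what has not been shown is a quaternary-carbon enamine adding to an α-methyl β-substituted enone. The one ring closes by a 6-(enolendo)-exo-trig aldol through a chair transition state. C1 (S) is set in the Michael step by the catalyst, which should expose the Re face of the β-carbon of the (E)-configured iminium ion. C5 (R) is set by the substrate: the aldol is reversible and the chair with the hydroxyl equatorial and cis to the C1 arm is the thermodynamic sink. C2 (S, methyl equatorial) follows by enol or enamine equilibration and is removed in step 4. The step needs chemoselectivity for the cross reaction and regioselectivity in the aldol, and the substrate secures both: after the Michael step the aldehyde has no α-hydrogen and can only be the acceptor, and closure from C4 gives a six-membered ring where closure from C2 would give a cyclobutane. Dehydration of the ketol is the process to avoid, hence the mild temperature and the carboxylic acid cocatalyst.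

Step 3
Reactants: 6 (2S,3S,5R)-5-hydroxy-3-{[(4-methoxybenzyl)oxy]methyl}-2,4,4-trimethylcyclohexan-1-one; 7 isovaleryl chloride (3-methylbutanoyl chloride)
Product: 8 (1R,3S,4S)-3-{[(4-methoxybenzyl)oxy]methyl}-2,2,4-trimethyl-5-oxocyclohexyl 3-methylbutanoate
Conditions: pyridine (3 equiv), DMAP (5 mol %), CH2Cl2, 0 °C
Reagents that add atoms: none
Why: O-acylation of a secondary alcohol with an acid chloride under nucleophilic catalysis; no stereocentre is touched, and the weak base and low temperature should keep E1cB loss of the new acyloxy group in check. From here on the ester blocks retro-aldol opening, so C5 is locked.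

Step 4
Reactants: 8 (1R,3S,4S)-3-{[(4-methoxybenzyl)oxy]methyl}-2,2,4-trimethyl-5-oxocyclohexyl 3-methylbutanoate
Product: 9 (1R,5R)-5-{[(4-methoxybenzyl)oxy]methyl}-4,6,6-trimethyl-3-{[(trifluoromethyl)sulfonyl]oxy}cyclohex-3-en-1-yl 3-methylbutanoate
Conditions: Tf2O (1.3 equiv), 2,6-di-tert-butyl-4-methylpyridine (1.6 equiv), CH2Cl2, 0 °C to rt
Reagents that add atoms: trifluoromethanesulfonic anhydride (Tf2O), O=S(=O)(OS(=O)(=O)C(F)(F)F)C(F)(F)F
Why: Enol triflate formation from a ketone with Tf2O and a hindered pyridine: O-triflation gives an oxocarbenium-type intermediate that loses an α-proton without passing through an enolate, so the β-acyloxy group at C5 should not be expelled. Proton loss is expected from the tertiary C2–H (more substituted enol triflate; the C4–H bonds are deactivated by the neighbouring C5 acyloxy group). C2 is erased on purpose, so any C2 epimer of 8 converges on 9; the changed descriptor at the arm-bearing carbon is a priority effect only.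

Step 5
Reactants: 9 (1R,5R)-5-{[(4-methoxybenzyl)oxy]methyl}-4,6,6-trimethyl-3-{[(trifluoromethyl)sulfonyl]oxy}cyclohex-3-en-1-yl 3-methylbutanoate
Product: 10 (1R,5S)-5-{[(4-methoxybenzyl)oxy]methyl}-4,6,6-trimethylcyclohex-3-en-1-yl 3-methylbutanoate
Conditions: Pd(OAc)2 (5 mol %), PPh3 (10 mol %), HCO2H (2 equiv), n-Bu3N (3 equiv), DMF, 60 °C
Reagents that add atoms: none
Why: Palladium-catalysed formate reduction of an enol triflate: oxidative addition of zerovalent palladium to the C–OTf bond, formate exchange, loss of CO2 and C–H reductive elimination. The olefin position is dictated by the triflate, and the ester (homoallylic), the benzyl-type ether and both stereocentres are not involved.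

Step 6
Reactants: 10 (1R,5S)-5-{[(4-methoxybenzyl)oxy]methyl}-4,6,6-trimethylcyclohex-3-en-1-yl 3-methylbutanoate
Product: 11 (1R,5S)-5-(hydroxymethyl)-4,6,6-trimethylcyclohex-3-en-1-yl 3-methylbutanoate
Conditions: DDQ (1.3 equiv), CH2Cl2/pH 7 buffer 10:1, 0 °C
Reagents that add atoms: none
Why: Oxidative cleavage of a 4-methoxybenzyl ether by DDQ: hydride abstraction from the electron-rich benzylic position and hydrolysis of the oxocarbenium ion, the oxygen of water ending in the aldehyde by-product. Buffered, cold conditions should leave the olefin and ester alone and give acyl transfer no catalyst.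

Step 7
Reactants: 11 (1R,5S)-5-(hydroxymethyl)-4,6,6-trimethylcyclohex-3-en-1-yl 3-methylbutanoate; 12 umbelliferone (7-hydroxy-2H-chromen-2-one)
Product: 13 (1R,5S)-4,6,6-trimethyl-5-{[(2-oxo-2H-chromen-7-yl)oxy]methyl}cyclohex-3-en-1-yl 3-methylbutanoate
Conditions: PPh3 (1.6 equiv), DIAD (1.6 equiv), 12 (1.5 equiv), THF, 0 °C to rt
Reagents that add atoms: none
Why: Mitsunobu etherification of a primary alcohol with an acidic phenol (pKa about 8); substitution occurs at the CH2 carbon, so neither stereocentre is involved. The near-neutral conditions should spare the ester and the coumarin lactone.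

## Compound list

1 | 2-[(4-methoxybenzyl)oxy]acetaldehyde | COc1ccc(COCC=O)cc1 | starting material
2 | 3-(triphenylphosphoranylidene)butan-2-one | CC(=O)C(C)=P(c1ccccc1)(c1ccccc1)c1ccccc1 | starting material
3 | (E)-5-[(4-methoxybenzyl)oxy]-3-methylpent-3-en-2-one | CC(=O)/C(C)=C/COCc1ccc(OC)cc1 | intermediate
4 | isobutyraldehyde (2-methylpropanal) | CC(C)C=O | starting material
5 | (3S)-3-{[(4-methoxybenzyl)oxy]methyl}-2,2,4-trimethyl-5-oxohexanal (C4 epimers) | CC(=O)C(C)[C@H](COCc1ccc(OC)cc1)C(C)(C)C=O | intermediate (not isolated)
6 | (2S,3S,5R)-5-hydroxy-3-{[(4-methoxybenzyl)oxy]methyl}-2,4,4-trimethylcyclohexan-1-one (all-equatorial ketol) | C[C@@H]1C(=O)C[C@@H](O)C(C)(C)[C@H]1COCc1ccc(OC)cc1 | intermediate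
7 | isovaleryl chloride (3-methylbutanoyl chloride) | CC(C)CC(=O)Cl | starting material
8 | (1R,3S,4S)-3-{[(4-methoxybenzyl)oxy]methyl}-2,2,4-trimethyl-5-oxocyclohexyl 3-methylbutanoate | C[C@@H]1C(=O)C[C@@H](OC(=O)CC(C)C)C(C)(C)[C@H]1COCc1ccc(OC)cc1 | intermediate
9 | (1R,5R)-5-{[(4-methoxybenzyl)oxy]methyl}-4,6,6-trimethyl-3-{[(trifluoromethyl)sulfonyl]oxy}cyclohex-3-en-1-yl 3-methylbutanoate | CC1=C(OS(=O)(=O)C(F)(F)F)C[C@@H](OC(=O)CC(C)C)C(C)(C)[C@H]1COCc1ccc(OC)cc1 | intermediate
10 | (1R,5S)-5-{[(4-methoxybenzyl)oxy]methyl}-4,6,6-trimethylcyclohex-3-en-1-yl 3-methylbutanoate | CC1=CC[C@@H](OC(=O)CC(C)C)C(C)(C)[C@H]1COCc1ccc(OC)cc1 | intermediate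
11 | (1R,5S)-5-(hydroxymethyl)-4,6,6-trimethylcyclohex-3-en-1-yl 3-methylbutanoate | CC1=CC[C@@H](OC(=O)CC(C)C)C(C)(C)[C@H]1CO | intermediate
12 | umbelliferone (7-hydroxy-2H-chromen-2-one) | Oc1ccc2ccc(=O)oc2c1 | starting material
13 | (1R,5S)-4,6,6-trimethyl-5-{[(2-oxo-2H-chromen-7-yl)oxy]methyl}cyclohex-3-en-1-yl 3-methylbutanoate | CC1=CC[C@@H](OC(=O)CC(C)C)C(C)(C)[C@H]1COc1ccc2ccc(=O)oc2c1 | target

## Step count and least certain steps

Total step count: 7. Longest linear sequence: 7 steps (1 to 13).

**Step 2 (key step, carries the new-method label).**
- What may go wrong: the two reacting carbons are both hindered, so C–C bond formation may be too slow to compete with self-condensation of 4 and with γ-deprotonation of the iminium ion of 3 (isomerisation toward an enol ether and loss of the benzyl-type alcohol). Facial selectivity at C1 may be low. The ketol may dehydrate.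
- Fallback (known chemistry, from 3 and 4 back to 6): 4 is silylated (TMSCl, Et3N, DMF, 80 °C) to 2-methyl-1-(trimethylsilyloxy)prop-1-ene F1. F1 is added to 3 in a Mukaiyama–Michael reaction (TiCl4, CH2Cl2, −78 °C) to give racemic 3-{[(4-methoxybenzyl)oxy]methyl}-2,2,4-trimethyl-5-oxohexanal F2. Mild base (K2CO3, MeOH, 0 °C) should close and equilibrate F2 to the racemic all-equatorial ketol, a 1:1 mixture of 6 and its enantiomer (2R,3R,5S)-5-hydroxy-3-{[(4-methoxybenzyl)oxy]methyl}-2,4,4-trimethylcyclohexan-1-one F3. Preparative chromatography on a chiral stationary phase removes F3, and the route is rejoined at 6.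

**Step 4.**
- What may go wrong: proton loss toward C4 instead of C2, since the tetrasubstituted enol derivative suffers allylic strain against the C1 arm, and attack of the anhydride on the electron-rich benzyl ether. A regioisomeric triflate would be an allylic ester and should be degraded in step 5, which eases purification but costs material.
- Fallback (from 8 back to 9): equilibrating soft enolisation (TMSCl, NaI, Et3N, MeCN, 0 °C to rt) gives (1R,5R)-5-{[(4-methoxybenzyl)oxy]methyl}-4,6,6-trimethyl-3-[(trimethylsilyl)oxy]cyclohex-3-en-1-yl 3-methylbutanoate F4. F4 can be purified, and the unwanted regioisomer can be hydrolysed back to 8 and recycled. Fluoride-triggered triflation of F4 (CsF, PhNTf2, DME, rt) then gives 9 regiospecifically.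

**Step 3.**
- What may go wrong: base-induced E1cB loss of the isovalerate from the β-acyloxy ketone, during acylation or on storage, and retro-aldol opening of 6 before it is acylated.
- Fallback (from 6 back to 10):
  - Silylation (TBSOTf, 2,6-lutidine, CH2Cl2, −78 °C) gives (2S,3S,5R)-5-[(tert-butyldimethylsilyl)oxy]-3-{[(4-methoxybenzyl)oxy]methyl}-2,4,4-trimethylcyclohexan-1-one F5.
  - Triflation as in step 4 gives (3R,5R)-5-[(tert-butyldimethylsilyl)oxy]-3-{[(4-methoxybenzyl)oxy]methyl}-2,4,4-trimethylcyclohex-1-en-1-yl trifluoromethanesulfonate F6.
  - Reduction as in step 5 gives tert-butyl{[(1R,5S)-5-{[(4-methoxybenzyl)oxy]methyl}-4,6,6-trimethylcyclohex-3-en-1-yl]oxy}dimethylsilane F7.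
  - TBAF (THF, rt) gives (1R,5S)-5-{[(4-methoxybenzyl)oxy]methyl}-4,6,6-trimethylcyclohex-3-en-1-ol F8.
  - Acylation of F8 with 7 (pyridine, DMAP, CH2Cl2), now with no carbonyl β to the ester oxygen, gives 10. This costs two extra steps.

**Step 7.**
- What may go wrong: slow substitution at the β-branched C7, which lets the activated alcohol decompose, and acyl transfer from O5 to the cis O7 in 11 if it is kept or exposed to base.
- Fallback (from 11 back to 13): sulfonylation (Tf2O, pyridine, CH2Cl2, −78 °C) gives (1R,5S)-4,6,6-trimethyl-5-({[(trifluoromethyl)sulfonyl]oxy}methyl)cyclohex-3-en-1-yl 3-methylbutanoate F9. F9 is displaced by the caesium salt of 12 (Cs2CO3, MeCN, 0 °C to rt) to give 13.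

## Further compounds

F1 | step 2 | 2-methyl-1-(trimethylsilyloxy)prop-1-ene | CC(C)=CO[Si](C)(C)C
F2 | step 2 | racemic 3-{[(4-methoxybenzyl)oxy]methyl}-2,2,4-trimethyl-5-oxohexanal | CC(=O)C(C)C(COCc1ccc(OC)cc1)C(C)(C)C=O
F3 | step 2 | (2R,3R,5S)-5-hydroxy-3-{[(4-methoxybenzyl)oxy]methyl}-2,4,4-trimethylcyclohexan-1-one (enantiomer of 6) | C[C@H]1C(=O)C[C@H](O)C(C)(C)[C@@H]1COCc1ccc(OC)cc1
F4 | step 4 | (1R,5R)-5-{[(4-methoxybenzyl)oxy]methyl}-4,6,6-trimethyl-3-[(trimethylsilyl)oxy]cyclohex-3-en-1-yl 3-methylbutanoate | CC1=C(O[Si](C)(C)C)C[C@@H](OC(=O)CC(C)C)C(C)(C)[C@H]1COCc1ccc(OC)cc1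
F5 | step 3 | (2S,3S,5R)-5-[(tert-butyldimethylsilyl)oxy]-3-{[(4-methoxybenzyl)oxy]methyl}-2,4,4-trimethylcyclohexan-1-one | C[C@@H]1C(=O)C[C@@H](O[Si](C)(C)C(C)(C)C)C(C)(C)[C@H]1COCc1ccc(OC)cc1
F6 | step 3 | (3R,5R)-5-[(tert-butyldimethylsilyl)oxy]-3-{[(4-methoxybenzyl)oxy]methyl}-2,4,4-trimethylcyclohex-1-en-1-yl trifluoromethanesulfonate | CC1=C(OS(=O)(=O)C(F)(F)F)C[C@@H](O[Si](C)(C)C(C)(C)C)C(C)(C)[C@H]1COCc1ccc(OC)cc1
F7 | step 3 | tert-butyl{[(1R,5S)-5-{[(4-methoxybenzyl)oxy]methyl}-4,6,6-trimethylcyclohex-3-en-1-yl]oxy}dimethylsilane | CC1=CC[C@@H](O[Si](C)(C)C(C)(C)C)C(C)(C)[C@H]1COCc1ccc(OC)cc1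
F8 | step 3 | (1R,5S)-5-{[(4-methoxybenzyl)oxy]methyl}-4,6,6-trimethylcyclohex-3-en-1-ol | CC1=CC[C@@H](O)C(C)(C)[C@H]1COCc1ccc(OC)cc1
F9 | step 7 | (1R,5S)-4,6,6-trimethyl-5-({[(trifluoromethyl)sulfonyl]oxy}methyl)cyclohex-3-en-1-yl 3-methylbutanoate | CC1=CC[C@@H](OC(=O)CC(C)C)C(C)(C)[C@H]1COS(=O)(=O)C(F)(F)F
A1 | alternative 1 | 2,7,7-trimethylbicyclo[3.1.1]hept-2-en-6-one (chrysanthenone, enantiomer shown) | CC1=CC[C@@H](C2=O)C(C)(C)[C@H]12
A2 | alternative 1 | 2,3-epoxy-2,7,7-trimethylbicyclo[3.1.1]heptan-6-one (epoxide anti to the gem-dimethyl bridge) | C[C@]12O[C@H]1C[C@@H](C3=O)C(C)(C)[C@H]23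
A3 | alternative 1 | 2,3-epoxy-2,8,8-trimethyl-6-oxabicyclo[3.2.1]octan-7-one | C[C@]12O[C@H]1C[C@@H](OC3=O)C(C)(C)[C@H]23
A4 | alternative 2 | eucarvone (2,6,6-trimethylcyclohepta-2,4-dien-1-one) | CC1=CC=CC(C)(C)CC1=O
A5 | alternative 2 | (5R)-5-[(tert-butyldimethylsilyl)oxy]-7-diazo-2,6,6-trimethylcyclohept-2-en-1-one | CC1=CC[C@@H](O[Si](C)(C)C(C)(C)C)C(C)(C)C(=[N+]=[N-])C1=O
A6 | alternative 2 | methyl (1S,5R)-5-[(tert-butyldimethylsilyl)oxy]-2,6,6-trimethylcyclohex-2-ene-1-carboxylate | CC1=CC[C@@H](O[Si](C)(C)C(C)(C)C)C(C)(C)[C@H]1C(=O)OC
A7 | alternative 3 | cis-5-(iodomethyl)-4,4-dimethyl-3-(prop-1-en-2-yl)oxolan-2-one | CC(=C)[C@@H]1C(=O)O[C@H](CI)C1(C)C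
A8 | alternative 3 | 2,8,8-trimethyl-6-oxabicyclo[3.2.1]oct-2-en-7-one | CC1=CC[C@@H](OC2=O)C(C)(C)[C@H]12
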